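A direct plan would join the two aromatic halves by Claisen–Schmidt condensation to the 2′-hydroxychalcone A1. It would close ring C last, through the O1–C2 bond, by an amine–thiourea-catalysed oxa-Michael addition.
The side chain would be made by auxiliary-controlled alkylation as (S)-lavandulyl iodide A2 and joined to the iodoarene A3 by Negishi coupling. The ring would then be acetylated and stripped to the triol A4.
Weak point 1, the ring closure of A1: the enone carries no activating group and the C–O bond formation is reversible. The basic catalyst that forms C2 could also reopen it by retro-oxa-Michael reaction, so C2 would be set with poor and eroding control.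
Weak point 2, the selective double protection of A4: it would have to distinguish two chelated ortho-phenols, and this choice alone decides between the 8- and the 6-lavandulyl series. The surrounding sequence of protection, removal, reprotection and removal builds nothing.
Weak point 3, the run-up to A3 and A2: several steps would only recreate a phloroglucinol pattern that can be bought, and four more would serve one auxiliary. This gives a long linear sequence ending in a coupling at a doubly ortho-substituted iodide.

## Retrosynthetic overview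
- Key disconnection C2–C1′. C2 is benzylic to the 2′,4′-dioxygenated ring B and β to C4=O, so its O1–C2 bond opens and recloses easily, whereas the C2–C1′ bond does not. Ring B is therefore added last, as an arylboronic acid, by Rh-catalysed enantioselective 1,4-addition to a complete 8-lavandulyl-4H-chromen-4-one.
- Ring order: ring A is bought, ring C is closed early as a flat, achiral pyranone (enaminone annulation), and ring B is attached in the key step. There is no chalcone and no C–O ring closure at a stereocentre.
- C8 versus C6: in the bis-acetal of symmetric 2,4,6-trihydroxyacetophenone the one free phenol directs iodination to its ortho position and then becomes O1. The halogen must therefore end at C8, and each phenol is protected only once.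
- Side chain: C2″ is assembled on boron from three small pieces (homoprenyl carbamate, isopropenyl boronate, CH2) by lithiation–borylation and Matteson homologation. It is then joined to C8 by B-alkyl Suzuki coupling.

Key step: step 10

Remark on labels: C1″ is the ArCH2 carbon, C2″ the side-chain stereocentre, C3″ the CH2 of the prenyl arm.
Remark on descriptors: C2″ keeps one spatial arrangement throughout. It is called (S) in the boronic esters and (R) once C1″ is bound to ring A, only because the CIP ranking of its substituents changes.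

## Route

Step 1
Reactants: 1 4-methylpent-3-en-1-ol
Product: 2 4-methylpent-3-en-1-yl N,N-diisopropylcarbamate
Conditions: i-Pr2NC(O)Cl, Et3N, CH2Cl2, reflux
Reagents that add atoms: N,N-diisopropylcarbamoyl chloride, CC(C)N(C(C)C)C(=O)Cl
Why: O-Carbamoylation of the primary alcohol should give the carbamate that later directs the α-lithiation and acts as the leaving group of the 1,2-shift.

Step 2
Reactants: 2 4-methylpent-3-en-1-yl N,N-diisopropylcarbamate; 3 isopropenylboronic acid pinacol ester
Product: 6 2-[(3S)-2,6-dimethylhepta-1,5-dien-3-yl]-4,4,5,5-tetramethyl-1,3,2-dioxaborolane, via lithiated carbamate 4 (not isolated), via boronate complex 5 (not isolated)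
Conditions: s-BuLi, (+)-sparteine, Et2O, −78 °C; 3, −78 °C → rt; then 35 °C
Reagents that add atoms: none
Why: Lithiation–borylation (Hoppe-type asymmetric deprotonation, then 1,2-metallate rearrangement): s-BuLi/(+)-sparteine should remove the pro-R α-hydrogen to give the configurationally stable (R)-organolithium 4, boron is bound with retention to give 5, and the isopropenyl group then migrates from boron to carbon anti to the carbamate (inversion), which forms the C2″–isopropenyl bond and sets C2″ under reagent control.

Step 3
Reactants: 6 2-[(3S)-2,6-dimethylhepta-1,5-dien-3-yl]-4,4,5,5-tetramethyl-1,3,2-dioxaborolane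
Product: 8 2-[(2S)-5-methyl-2-(prop-1-en-2-yl)hex-4-en-1-yl]-4,4,5,5-tetramethyl-1,3,2-dioxaborolane, via chloromethyl boronate complex 7 (not isolated)
Conditions: BrCH2Cl, n-BuLi, THF, −78 °C → rt
Reagents that add atoms: bromochloromethane, ClCBr
Why: Matteson homologation: chloromethyllithium made in situ adds to boron and the secondary allylic carbon migrates with retention while chloride leaves, so C1″ is inserted without touching C2″.

Step 4
Reactants: 9 2′,4′,6′-trihydroxyacetophenone
Product: 10 1-[2,4-bis(ethoxymethoxy)-6-hydroxyphenyl]ethan-1-one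
Conditions: EtOCH2Cl (2.2 equiv), i-Pr2NEt, CH2Cl2, 0 °C → rt
Reagents that add atoms: chloromethyl ethyl ether, CCOCCl
Why: O-Alkylation of the symmetric triol: the 4-OH and one of the two equivalent ortho-OH groups react and the last OH is held back by its hydrogen bond to the acetyl group, so the single free phenol that will become O1 is defined without any regiochemical choice.

Step 5
Reactants: 10 1-[2,4-bis(ethoxymethoxy)-6-hydroxyphenyl]ethan-1-one
Product: 11 1-[4,6-bis(ethoxymethoxy)-2-hydroxy-3-iodophenyl]ethan-1-one
Conditions: NIS, DMF, 0 °C → rt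
Reagents that add atoms: N-iodosuccinimide, O=C1CCC(=O)N1I
Why: Electrophilic aromatic iodination: the free phenol activates its ortho position C3, which is also less crowded than C5 between two acetal ethers, so iodine should enter next to the future O1, that is at the future C8.

Step 6
Reactants: 11 1-[4,6-bis(ethoxymethoxy)-2-hydroxy-3-iodophenyl]ethan-1-one
Product: 13 5,7-bis(ethoxymethoxy)-8-iodo-4H-chromen-4-one, via enaminone 12 (not isolated)
Conditions: Me2NCH(OMe)2, toluene, 90 °C; concentrate; AcOH, CH2Cl2, 40 °C
Reagents that add atoms: N,N-dimethylformamide dimethyl acetal, COC(OC)N(C)C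
Why: Enaminone formation at the acetyl CH3, followed by acid-promoted addition–elimination of the only free phenol at the β-carbon (6-endo, loss of dimethylamine), is the standard chromone annulation; it closes ring C as a flat pyranone and necessarily places the iodine at C8.

Step 7
Reactants: 13 5,7-bis(ethoxymethoxy)-8-iodo-4H-chromen-4-one; 8 2-[(2S)-5-methyl-2-(prop-1-en-2-yl)hex-4-en-1-yl]-4,4,5,5-tetramethyl-1,3,2-dioxaborolane
Product: 14 5,7-bis(ethoxymethoxy)-8-[(2R)-5-methyl-2-(prop-1-en-2-yl)hex-4-en-1-yl]-4H-chromen-4-one
Conditions: Pd(OAc)2 (5 mol %), RuPhos (10 mol %), K3PO4, toluene/H2O 10:1, 80 °C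
Reagents that add atoms: none
Why: B-alkyl Suzuki–Miyaura coupling: the electron-poor iodochromone should undergo fast oxidative addition, the bulky electron-rich biarylphosphine favours reductive elimination over β-hydride elimination, and C2″ lies β to boron and is not involved.

Step 8
Reactants: 15 4-bromoresorcinol
Product: 16 1-bromo-2,4-bis(ethoxymethoxy)benzene
Conditions: EtOCH2Cl, i-Pr2NEt, CH2Cl2, 0 °C → rt
Reagents that add atoms: chloromethyl ethyl ether, CCOCCl
Why: O-Alkylation masks both phenols as small, base-stable acetal ethers that tolerate the organolithium step.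

Step 9
Reactants: 16 1-bromo-2,4-bis(ethoxymethoxy)benzene
Product: 19 [2,4-bis(ethoxymethoxy)phenyl]boronic acid, via aryllithium 17 (not isolated), via triisopropyl borate complex 18 (not isolated)
Conditions: n-BuLi, THF, −78 °C; B(Oi-Pr)3, −78 °C → rt; H2O, work-up at pH 6–7
Reagents that add atoms: triisopropyl borate, CC(C)OB(OC(C)C)OC(C)C; water, O
Why: Bromine–lithium exchange, faster at −78 °C than any directed ortho-metalation, fixes the metal at C1′, and borylation with hydrolysis gives the boronic acid.

Step 10
Reactants: 14 5,7-bis(ethoxymethoxy)-8-[(2R)-5-methyl-2-(prop-1-en-2-yl)hex-4-en-1-yl]-4H-chromen-4-one; 19 [2,4-bis(ethoxymethoxy)phenyl]boronic acid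
Product: 20 (2S)-2-[2,4-bis(ethoxymethoxy)phenyl]-5,7-bis(ethoxymethoxy)-8-[(2R)-5-methyl-2-(prop-1-en-2-yl)hex-4-en-1-yl]-2,3-dihydro-4H-chromen-4-one
Conditions: [RhCl(C2H4)2]2 (2.5 mol %), chiral 2,5-diarylbicyclo[2.2.2]octa-2,5-diene ligand (5.5 mol %, the enantiomer that exposes the Re face of C2), aq. KOH (10 mol %), toluene/H2O 10:1, 40 °C, 19 added in portions
Reagents that add atoms: none
Why: Hayashi–Miyaura asymmetric 1,4-addition, a reaction type established for chromones: the boronic acid transmetalates to a hydroxo-Rh(I)/chiral diene complex, the aryl–Rh species binds the C2=C3 bond of the flat pyranone, syn-carborhodation forms C2–C1′, and water protonates the oxa-π-allyl rhodium enolate at C3 and regenerates Rh–OH. No ring is closed in this step; ring C already exists and is only converted from the pyranone into the chroman-4-one, so neither strain nor entropy has to be paid. C2 is set by the ligand alone, which should leave only the Re face of C2 open to the aryl group and thus give (2S); the C2″ centre sits five bonds away and should cause no mismatch. The C–C bond is formed irreversibly under near-neutral conditions and without a free phenoxide, so the retro-oxa-Michael channel that scrambles C2 is not opened. The step needs 1,4- over 1,2-addition and enone over isolated-alkene selectivity: aryl–Rh(I) does not add to ketones of this type or to unactivated 1,1-di- and trisubstituted alkenes, and C2 is the only β-position on offer. The small, coordinating ortho-OCH2OEt group and the portionwise addition of 19 are meant to keep the addition ahead of protodeboronation.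

Step 11
Reactants: 20 (2S)-2-[2,4-bis(ethoxymethoxy)phenyl]-5,7-bis(ethoxymethoxy)-8-[(2R)-5-methyl-2-(prop-1-en-2-yl)hex-4-en-1-yl]-2,3-dihydro-4H-chromen-4-one
Product: 21 sophoraflavanone G, (2S)-2-(2,4-dihydroxyphenyl)-5,7-dihydroxy-8-[(2R)-5-methyl-2-(prop-1-en-2-yl)hex-4-en-1-yl]-2,3-dihydro-4H-chromen-4-one
Conditions: polymer-bound sulfonic acid (cat.), MeOH/THF, 40 °C; filter
Reagents that add atoms: none
Why: Acid-catalysed transacetalisation to methanol removes all four ethoxymethyl groups in one operation; the levelled acidity of a sulfonic acid resin in methanol should leave the two alkenes unprotonated and the absence of base should keep the O1–C2 bond closed, so neither stereocentre is touched.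

## Compound list
1 | 4-methylpent-3-en-1-ol | CC(C)=CCCO | starting material
2 | 4-methylpent-3-en-1-yl N,N-diisopropylcarbamate | CC(C)=CCCOC(=O)N(C(C)C)C(C)C | intermediate
3 | isopropenylboronic acid pinacol ester | C=C(C)B1OC(C)(C)C(C)(C)O1 | starting material
4 | (1R)-1-lithio-4-methylpent-3-en-1-yl N,N-diisopropylcarbamate | [Li][C@H](CC=C(C)C)OC(=O)N(C(C)C)C(C)C | intermediate
5 | lithium (R)-[1-(diisopropylcarbamoyloxy)-4-methylpent-3-en-1-yl](isopropenyl)(pinacolato)borate | [Li+].C=C(C)[B-]1(OC(C)(C)C(C)(C)O1)[C@H](CC=C(C)C)OC(=O)N(C(C)C)C(C)C | intermediate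
6 | 2-[(3S)-2,6-dimethylhepta-1,5-dien-3-yl]-4,4,5,5-tetramethyl-1,3,2-dioxaborolane | C=C(C)[C@H](CC=C(C)C)B1OC(C)(C)C(C)(C)O1 | intermediate
7 | lithium (chloromethyl)[(3S)-2,6-dimethylhepta-1,5-dien-3-yl](pinacolato)borate | [Li+].C=C(C)[C@H](CC=C(C)C)[B-]1(CCl)OC(C)(C)C(C)(C)O1 | intermediate
8 | 2-[(2S)-5-methyl-2-(prop-1-en-2-yl)hex-4-en-1-yl]-4,4,5,5-tetramethyl-1,3,2-dioxaborolane | C=C(C)[C@H](CC=C(C)C)CB1OC(C)(C)C(C)(C)O1 | intermediate
9 | 2′,4′,6′-trihydroxyacetophenone | CC(=O)c1c(O)cc(O)cc1O | starting material
10 | 1-[2,4-bis(ethoxymethoxy)-6-hydroxyphenyl]ethan-1-one | CC(=O)c1c(O)cc(OCOCC)cc1OCOCC | intermediate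
11 | 1-[4,6-bis(ethoxymethoxy)-2-hydroxy-3-iodophenyl]ethan-1-one | CC(=O)c1c(O)c(I)c(OCOCC)cc1OCOCC | intermediate
12 | (2E)-1-[4,6-bis(ethoxymethoxy)-2-hydroxy-3-iodophenyl]-3-(dimethylamino)prop-2-en-1-one | CN(C)/C=C/C(=O)c1c(O)c(I)c(OCOCC)cc1OCOCC | intermediate
13 | 5,7-bis(ethoxymethoxy)-8-iodo-4H-chromen-4-one | O=c1ccoc2c(I)c(OCOCC)cc(OCOCC)c12 | intermediate
14 | 5,7-bis(ethoxymethoxy)-8-[(2R)-5-methyl-2-(prop-1-en-2-yl)hex-4-en-1-yl]-4H-chromen-4-one | C=C(C)[C@H](CC=C(C)C)Cc1c(OCOCC)cc(OCOCC)c2c1occc2=O | intermediate
15 | 4-bromoresorcinol | Oc1ccc(Br)c(O)c1 | starting material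
16 | 1-bromo-2,4-bis(ethoxymethoxy)benzene | CCOCOc1ccc(Br)c(OCOCC)c1 | intermediate
17 | [2,4-bis(ethoxymethoxy)phenyl]lithium | [Li]c1ccc(OCOCC)cc1OCOCC | intermediate
18 | lithium [2,4-bis(ethoxymethoxy)phenyl]tri(propan-2-yloxy)borate | [Li+].CC(C)O[B-](OC(C)C)(OC(C)C)c1ccc(OCOCC)cc1OCOCC | intermediate
19 | [2,4-bis(ethoxymethoxy)phenyl]boronic acid | OB(O)c1ccc(OCOCC)cc1OCOCC | intermediate
20 | (2S)-2-[2,4-bis(ethoxymethoxy)phenyl]-5,7-bis(ethoxymethoxy)-8-[(2R)-5-methyl-2-(prop-1-en-2-yl)hex-4-en-1-yl]-2,3-dihydro-4H-chromen-4-one | C=C(C)[C@H](CC=C(C)C)Cc1c(OCOCC)cc(OCOCC)c2c1O[C@H](c1ccc(OCOCC)cc1OCOCC)CC2=O | intermediate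
21 | sophoraflavanone G | C=C(C)[C@H](CC=C(C)C)Cc1c(O)cc(O)c2c1O[C@H](c1ccc(O)cc1O)CC2=O | target

## Totals
- Total step count: 11.
- Longest linear sequence: 6 steps (9 → 10 → 11 → 13 → 14 → 20 → 21). The side-chain branch 1 → 2 → 6 → 8 → 14 → 20 → 21 is equally long.

## The three steps most likely to fail

**Step 10 (key step).** The hindered, electron-rich ortho-alkoxyaryl–rhodium species may insert slowly into the electron-rich chromone. Protodeboronation could then outrun the addition, or the chiral ligand could lose its facial selectivity. The fallback sets out from 14 and 19. The addition would be run without stereocontrol, using the more active achiral complex [Rh(OH)(cod)]2 in dioxane/H2O, to give the C2-epimeric protected flavanone F1. A Noyori-type transfer hydrogenation under basic conditions (RuCl(p-cymene)(TsDPEN), HCO2H/DBU, MeCN) would follow. Base-induced retro-oxa-Michael/oxa-Michael equilibration interconverts the C2 epimers while only the (2S)-ketone is reduced quickly, so the mixture should funnel into the cis-(2S,4S)-flavan-4-ol F2. Oxidation with Dess–Martin periodinane (NaHCO3, CH2Cl2) would come back to the route at 20.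

**Step 7.** Transmetalation of the β-branched pinacol boronate to a doubly ortho-substituted aryl–palladium species may be slow. Hydroxide-induced opening of the pyranone ring, protodeiodination and β-hydride elimination would then have time to compete. The fallback sets out from 11 and 8 and makes the C8–C1″ bond before ring C exists. On this base-stable iodophenol the strongly activating conditions for primary pinacol boronates can be used (Pd(OAc)2, RuPhos, KOH, THF/H2O, 70 °C). This would give the 3′-lavandulyl acetophenone F3. Treatment with Me2NCH(OMe)2 would give the side-chain-bearing enaminone F4, and AcOH in CH2Cl2 would close ring C and come back to the route at 14.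

**Step 11.** Two processes may compete with the cleavage of the last acetal: acid-induced addition of the freed 7-OH to the isopropenyl group, and acid-induced opening of the O1–C2 bond, assisted by the freed 2′- and 4′-OH groups. The fallback sets out from 20 and avoids Brønsted acid altogether. TMSOTf and 2,2′-bipyridyl in MeCN at 0 °C would exchange the four aryl acetal ethers for silyl groups under non-acidic conditions, giving the tetrakis(trimethylsilyl) ether F5. Brief hydrolysis with water at neutral pH would come back to the route at 21.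

## Further compounds
F1 | step 10 | (2RS)-2-[2,4-bis(ethoxymethoxy)phenyl]-5,7-bis(ethoxymethoxy)-8-[(2R)-5-methyl-2-(prop-1-en-2-yl)hex-4-en-1-yl]-2,3-dihydro-4H-chromen-4-one | C=C(C)[C@H](CC=C(C)C)Cc1c(OCOCC)cc(OCOCC)c2c1OC(c1ccc(OCOCC)cc1OCOCC)CC2=O
F2 | step 10 | (2S,4S)-2-[2,4-bis(ethoxymethoxy)phenyl]-5,7-bis(ethoxymethoxy)-8-[(2R)-5-methyl-2-(prop-1-en-2-yl)hex-4-en-1-yl]-3,4-dihydro-2H-chromen-4-ol | C=C(C)[C@H](CC=C(C)C)Cc1c(OCOCC)cc(OCOCC)c2c1O[C@H](c1ccc(OCOCC)cc1OCOCC)C[C@@H]2O
F3 | step 7 | 1-{4,6-bis(ethoxymethoxy)-2-hydroxy-3-[(2R)-5-methyl-2-(prop-1-en-2-yl)hex-4-en-1-yl]phenyl}ethan-1-one | C=C(C)[C@H](CC=C(C)C)Cc1c(OCOCC)cc(OCOCC)c(C(C)=O)c1O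
F4 | step 7 | (2E)-1-{4,6-bis(ethoxymethoxy)-2-hydroxy-3-[(2R)-5-methyl-2-(prop-1-en-2-yl)hex-4-en-1-yl]phenyl}-3-(dimethylamino)prop-2-en-1-one | C=C(C)[C@H](CC=C(C)C)Cc1c(OCOCC)cc(OCOCC)c(C(=O)/C=C/N(C)C)c1O
F5 | step 11 | sophoraflavanone G 5,7,2′,4′-tetrakis(trimethylsilyl) ether | C=C(C)[C@H](CC=C(C)C)Cc1c(O[Si](C)(C)C)cc(O[Si](C)(C)C)c2c1O[C@H](c1ccc(O[Si](C)(C)C)cc1O[Si](C)(C)C)CC2=O
A1 | direct plan | (E)-2′-hydroxy-3′-[(2R)-5-methyl-2-(prop-1-en-2-yl)hex-4-en-1-yl]-2,4,4′,6′-tetrakis(methoxymethoxy)chalcone | C=C(C)[C@H](CC=C(C)C)Cc1c(OCOC)cc(OCOC)c(C(=O)/C=C/c2ccc(OCOC)cc2OCOC)c1O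
A2 | direct plan | (2S)-1-iodo-5-methyl-2-(prop-1-en-2-yl)hex-4-ene | C=C(C)[C@H](CC=C(C)C)CI
A3 | direct plan | 2-iodo-1,3,5-tris(methoxymethoxy)benzene | COCOc1cc(OCOC)c(I)c(OCOC)c1
A4 | direct plan | 1-{2,4,6-trihydroxy-3-[(2R)-5-methyl-2-(prop-1-en-2-yl)hex-4-en-1-yl]phenyl}ethan-1-one | C=C(C)[C@H](CC=C(C)C)Cc1c(O)cc(O)c(C(C)=O)c1O
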